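The ten-membered ring (germacrane numbering) is cut at C8–C9 by an anionic oxy-Cope rearrangement. The target hides the 3-oxy-1,5-diene C8=C7–C6(O)–C1–C10=C9, and its cis C4=C5 olefin with the C3 oxygen is the ring olefin of a carveol. The precursor is therefore an (S)-carvone-derived cyclohex-2-en-1-ol whose C6 carries the alkoxide and an (E)-2-(PMB-oxy)vinyl group and whose C1 carries isopropenyl. In one operation the rearrangement forms C8–C9, expands the six-membered ring to the cyclodecadienone, sets C8 by chirality transfer and gives a C6 enolate that is alkylated at C7 with the lactone carbons. C8 is inverted during the late esterification.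

Key step: step 7

Remark: germacrane numbering is used for all ten-membered compounds: ring C1–C10, C4 (methyl C15)=C5, C6 (lactone oxygen), C7 (bears C11), C8 (ester oxygen), C9 (CH2), C10 (OH and methyl C14), C11–C13 lactone carbons. α/β refer to the usual germacranolide drawing with H-7 α. In these terms the target is 3β,10α-dihydroxy-8β-isobutyryloxy-germacra-4Z,11(13)-dien-12,6α-olide. TBS = tert-butyldimethylsilyl, PMB = 4-methoxybenzyl. Compounds 1, 5, 6, 11 and 22 are assumed to be purchased.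

Step 1
Reactants: 1 (S)-(+)-carvone
Product: 2 (1S,5S)-cis-carveol
Conditions: NaBH4, CeCl3·7H2O, MeOH, 0 °C
Reagents that add atoms: none
Why: Luche reduction: the cerium-activated carbonyl takes hydride 1,2 and axially on the half-chair that holds the isopropenyl group equatorial, so the new carbinol centre (the later C3) should be S with OH cis to isopropenyl.

Step 2
Reactants: 2 (1S,5S)-cis-carveol
Product: 3 TBS ether of (1S,5S)-cis-carveol
Conditions: TBSCl, imidazole, DMF, rt
Reagents that add atoms: tert-butyldimethylsilyl chloride CC(C)(C)[Si](C)(C)Cl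
Why: Imidazole-promoted silylation of the secondary allylic alcohol masks the C3 oxygen for the organometallic, hydride and base steps and touches no stereocenter.

Step 3
Reactants: 3 TBS ether of (1S,5S)-cis-carveol
Product: 4 (4S,6S)-4-(TBS-oxy)-3-methyl-6-(prop-1-en-2-yl)cyclohex-2-en-1-one
Conditions: CrO3, 3,5-dimethylpyrazole, CH2Cl2, −20 °C
Reagents that add atoms: chromium trioxide O=[Cr](=O)=O
Why: Chromium trioxide–3,5-dimethylpyrazole allylic oxidation should convert the only ring methylene allylic to the electron-rich trisubstituted olefin into the enone carbonyl (the later C6), the silylated carbinol C–H and the isopropenyl group being less reactive; both stereocenters are retained and the cis isomer is also the more stable one at the enolizable centre.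

Step 4
Reactants: 5 4-methoxybenzyl alcohol; 6 trichloroethylene
Product: 7 (E)-1,2-dichlorovinyl 4-methoxybenzyl ether
Conditions: KH, THF, 0 °C to rt
Reagents that add atoms: none
Why: Alkoxide-induced dehydrochlorination of trichloroethylene to dichloroacetylene, anti addition of the alkoxide and protonation (the known route to 1,2-dichlorovinyl ethers as ynol ether precursors) should give the (E)-ether.

Step 5
Reactants: 7 (E)-1,2-dichlorovinyl 4-methoxybenzyl ether; 4 (4S,6S)-4-(TBS-oxy)-3-methyl-6-(prop-1-en-2-yl)cyclohex-2-en-1-one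
Product: 9 (1S,4S,6S)-4-(TBS-oxy)-1-[(PMB-oxy)ethynyl]-3-methyl-6-(prop-1-en-2-yl)cyclohex-2-en-1-ol, via lithium alkoxyacetylide 8 (not isolated)
Conditions: n-BuLi (2.2 equiv), THF, −78 to −40 °C; then 4, −78 °C; aq. NH4Cl
Reagents that add atoms: none
Why: Dehydrochlorination and chlorine–lithium exchange of 7 give the lithium alkoxyacetylide, which should add 1,2 to the enone carbonyl from the face opposite the adjacent equatorial isopropenyl group (equatorial attack), so the new tertiary carbinol C6 has OH cis and the alkynyl group trans to isopropenyl; the minor epimer is to be removed by chromatography.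

Step 6
Reactants: 9 (1S,4S,6S)-4-(TBS-oxy)-1-[(PMB-oxy)ethynyl]-3-methyl-6-(prop-1-en-2-yl)cyclohex-2-en-1-ol
Product: 10 (1S,4S,6S)-4-(TBS-oxy)-1-[(E)-2-(PMB-oxy)ethenyl]-3-methyl-6-(prop-1-en-2-yl)cyclohex-2-en-1-ol
Conditions: LiAlH4, THF, 0 °C to rt; aq. KNaC4H4O6 work-up
Reagents that add atoms: none
Why: Hydroxyl-directed trans-hydroalumination of the propargylic alkoxide by LiAlH4 and protonolysis should deliver the (E)-enol ether, the geometry that places the oxygen equatorial in the coming chair transition state.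

Step 7
Reactants: 10 (1S,4S,6S)-4-(TBS-oxy)-1-[(E)-2-(PMB-oxy)ethenyl]-3-methyl-6-(prop-1-en-2-yl)cyclohex-2-en-1-ol; 11 ethyl iodoacetate
Product: 14 ethyl 3β-(TBS-oxy)-8α-(PMB-oxy)-6-oxo-13-norgermacra-1(10)E,4Z-dien-12-oate, via potassium alkoxide 12 (not isolated), via ten-membered potassium enolate 13 (not isolated)
Conditions: KN(SiMe3)2, 18-crown-6, THF, −78 to −10 °C; then 11, −78 °C; AcOH quench at −78 °C
Reagents that add atoms: none
Why: The potassium alkoxide 12 should undergo an anionic oxy-Cope ([3,3]-sigmatropic) rearrangement of the 3-oxido-1,5-diene C8=C7–C6(O−)–C1–C10=C9, the closest known type being the alkoxide-accelerated ring expansion of trans-1,2-dialkenylcyclohexanols to cyclodec-5-enones with in situ enolate alkylation, so that the C8–C9 σ-bond forms as C1–C6 breaks. The ten-membered ring is closed by a four-atom ring expansion of the cyclohexene through a six-membered chair transition state in which C5, C2 and the (E)-OPMB group are all equatorial; the cyclohexene C4=C5 bond is carried over as the 4Z olefin and the chair delivers the 1(10)E olefin. C8 is set (8S, oxygen α) by chirality transfer from C1 (S), which is destroyed, through the (E) geometry of the enol ether. C7 is set (C11 β) by alkylation of the nascent E-configured ring enolate 13 on its outer face, anti to the C8–OPMB group, because the inner face is blocked across the ring by C1=C10. The step needs chair over boat selectivity (secured by the all-equatorial arrangement), C- over O-alkylation (soft iodide) and survival of the β-alkoxy enolate, whose C8–O bond lies near the nodal plane of the enolate in the ring and is therefore poorly aligned for E1cB loss. The C8 epimer obtained here is corrected in step 13.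

Step 8
Reactants: 14 ethyl 3β-(TBS-oxy)-8α-(PMB-oxy)-6-oxo-13-norgermacra-1(10)E,4Z-dien-12-oate
Product: 15 ethyl 1β,10α-epoxy-3β-(TBS-oxy)-8α-(PMB-oxy)-6-oxo-13-norgermacr-4Z-en-12-oate
Conditions: mCPBA, NaHCO3, CH2Cl2, 0 °C
Reagents that add atoms: 3-chloroperoxybenzoic acid O=C(OO)c1cccc(Cl)c1
Why: Prilezhaev epoxidation by the electrophilic peracid should take the strained, electron-rich E-C1=C10 olefin and leave the enone olefin untouched; attack on the exposed outer face of the trans-cyclodecene unit, away from C6 and C7, gives the 1β,10α-epoxide (C10 oxygen α, methyl β).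

Step 9
Reactants: 15 ethyl 1β,10α-epoxy-3β-(TBS-oxy)-8α-(PMB-oxy)-6-oxo-13-norgermacr-4Z-en-12-oate
Product: 16 3β-(TBS-oxy)-8α-(PMB-oxy)-13-norgermacr-4Z-ene-6α,10α,12-triol
Conditions: LiAlH4, LiI, Et2O, −78 °C; then THF, 0 to 60 °C
Reagents that add atoms: none
Why: Chelation-controlled hydride reduction in which Li+ bridges the C6 carbonyl and the C8 PMB ether and hydride adds to the chair chelate holding C5 and C9 equatorial should give the 1,3-syn 6α-alcohol (6-OH trans to C11); on warming the ester is reduced to the C12 alcohol and hydride opens the epoxide by SN2 attack at the secondary C1, which leaves the 10α tertiary alcohol with retention at C10.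

Step 10
Reactants: 16 3β-(TBS-oxy)-8α-(PMB-oxy)-13-norgermacr-4Z-ene-6α,10α,12-triol
Product: 17 3β-(TBS-oxy)-10α-hydroxy-8α-(PMB-oxy)-13-norgermacr-4Z-en-12,6α-olide
Conditions: TEMPO (cat.), PhI(OAc)2, CH2Cl2, rt
Reagents that add atoms: none
Why: Oxoammonium (TEMPO/PhI(OAc)2) oxidation of the primary C12 alcohol gives the aldehyde, which should close to the five-membered lactol with the 6α-hydroxyl and be oxidized on to the trans-fused γ-lactone; the tertiary alcohol is inert and no stereocenter changes.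

Step 11
Reactants: 17 3β-(TBS-oxy)-10α-hydroxy-8α-(PMB-oxy)-13-norgermacr-4Z-en-12,6α-olide
Product: 20 3β-(TBS-oxy)-10α-hydroxy-8α-(PMB-oxy)germacra-4Z,11(13)-dien-12,6α-olide, via Mannich base 18 (not isolated), via trimethylammonium iodide 19 (not isolated)
Conditions: LiN(iPr)2 (3 equiv), THF, −78 °C; CH2=NMe2+ I−, −78 °C to rt; then MeI, MeOH, rt; then aq. NaHCO3, CH2Cl2
Reagents that add atoms: Eschenmoser's salt C=[N+](C)C.[I-]; iodomethane CI
Why: Eschenmoser methylenation: the lithium lactone enolate (the tertiary alcohol is carried as its lithium alkoxide) is aminomethylated at C11 in a Mannich reaction, and N-methylation followed by base-induced elimination of trimethylamine (which carries off the methyl from iodomethane) should give the exocyclic C11=C13 olefin.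

Step 12
Reactants: 20 3β-(TBS-oxy)-10α-hydroxy-8α-(PMB-oxy)germacra-4Z,11(13)-dien-12,6α-olide
Product: 21 3β-(TBS-oxy)-8α,10α-dihydroxygermacra-4Z,11(13)-dien-12,6α-olide
Conditions: DDQ, CH2Cl2/aq. pH 7 buffer (NaH2PO4/Na2HPO4), 0 °C
Reagents that add atoms: none
Why: DDQ oxidizes the electron-rich PMB ether to the benzylic oxocarbenium ion, which water should hydrolyse to the free 8α-alcohol and 4-methoxybenzaldehyde; silyl ether, olefins and lactone are not affected under buffered conditions.

Step 13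
Reactants: 21 3β-(TBS-oxy)-8α,10α-dihydroxygermacra-4Z,11(13)-dien-12,6α-olide; 22 isobutyric acid
Product: 23 3β-(TBS-oxy)-10α-hydroxy-8β-(isobutyryloxy)germacra-4Z,11(13)-dien-12,6α-olide
Conditions: PPh3, DIAD (betaine pre-formed), toluene, 0 °C to rt
Reagents that add atoms: none
Why: Mitsunobu esterification: the 8α-hydroxyl is activated as the oxyphosphonium ion and displaced by isobutyrate in an SN2 step with inversion, which should give the 8β-ester (8R), while the tertiary C10 hydroxyl cannot be activated; the betaine is pre-formed so that free PPh3 does not add to the methylene lactone.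

Step 14
Reactants: 23 3β-(TBS-oxy)-10α-hydroxy-8β-(isobutyryloxy)germacra-4Z,11(13)-dien-12,6α-olide
Product: 24 3β,10α-dihydroxy-8β-(isobutyryloxy)germacra-4Z,11(13)-dien-12,6α-olide (CNP0163972.1)
Conditions: HF·pyridine, pyridine, THF, 0 °C to rt
Reagents that add atoms: none
Why: Fluoride cleaves the Si–O bond of the secondary allylic TBS ether under weakly acidic conditions that should spare the isobutyrate, the α-methylene lactone and the tertiary alcohol, to give the target.

Compound list
1 | (S)-(+)-carvone | O=C1C(C)=CC[C@H](C(C)=C)C1 | starting material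
2 | (1S,5S)-cis-carveol | O[C@@H]1C(C)=CC[C@H](C(C)=C)C1 | intermediate
3 | TBS ether of (1S,5S)-cis-carveol | CC(C)(C)[Si](C)(C)O[C@@H]1C(C)=CC[C@H](C(C)=C)C1 | intermediate
4 | (4S,6S)-4-(TBS-oxy)-3-methyl-6-(prop-1-en-2-yl)cyclohex-2-en-1-one | CC(C)(C)[Si](C)(C)O[C@@H]1C(C)=CC(=O)[C@H](C(C)=C)C1 | intermediate
5 | 4-methoxybenzyl alcohol | COc1ccc(CO)cc1 | starting material
6 | trichloroethylene | ClC=C(Cl)Cl | starting material
7 | (E)-1,2-dichlorovinyl 4-methoxybenzyl ether | COc1ccc(CO/C(Cl)=C\Cl)cc1 | intermediate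
8 | lithium [(4-methoxybenzyl)oxy]acetylide | [Li]C#COCc1ccc(OC)cc1 | intermediate (not isolated)
9 | (1S,4S,6S)-4-(TBS-oxy)-1-[(PMB-oxy)ethynyl]-3-methyl-6-(prop-1-en-2-yl)cyclohex-2-en-1-ol (OH cis to isopropenyl) | CC(C)(C)[Si](C)(C)O[C@@H]1C(C)=C[C@@](O)(C#COCc2ccc(OC)cc2)[C@H](C(C)=C)C1 | intermediate
10 | (1S,4S,6S)-4-(TBS-oxy)-1-[(E)-2-(PMB-oxy)ethenyl]-3-methyl-6-(prop-1-en-2-yl)cyclohex-2-en-1-ol | CC(C)(C)[Si](C)(C)O[C@@H]1C(C)=C[C@@](O)(/C=C/OCc2ccc(OC)cc2)[C@H](C(C)=C)C1 | intermediate
11 | ethyl iodoacetate | CCOC(=O)CI | starting material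
12 | potassium alkoxide of 10 | CC(C)(C)[Si](C)(C)O[C@@H]1C(C)=C[C@@]([O-])(/C=C/OCc2ccc(OC)cc2)[C@H](C(C)=C)C1.[K+] | intermediate (not isolated)
13 | potassium C6 enolate of 3β-(TBS-oxy)-8α-(PMB-oxy)cyclodeca-1(10)E,4Z,6-trien-6-olate (ring-E enolate) | [K+].[O-]/C1=C\[C@@H](OCc2ccc(OC)cc2)C/C(C)=C/C[C@H](O[Si](C)(C)C(C)(C)C)/C(C)=C\1 | intermediate (not isolated)
14 | ethyl 3β-(TBS-oxy)-8α-(PMB-oxy)-6-oxo-13-norgermacra-1(10)E,4Z-dien-12-oate (7α-H) | O=C1/C=C(/C)[C@@H](O[Si](C)(C)C(C)(C)C)C/C=C(C)/C[C@H](OCc2ccc(OC)cc2)[C@H]1CC(=O)OCC | intermediate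
15 | ethyl 1β,10α-epoxy-3β-(TBS-oxy)-8α-(PMB-oxy)-6-oxo-13-norgermacr-4Z-en-12-oate | O=C1/C=C(/C)[C@@H](O[Si](C)(C)C(C)(C)C)C[C@H]2O[C@]2(C)C[C@H](OCc3ccc(OC)cc3)[C@H]1CC(=O)OCC | intermediate
16 | 3β-(TBS-oxy)-8α-(PMB-oxy)-13-norgermacr-4Z-ene-6α,10α,12-triol | O[C@@H]1/C=C(/C)[C@@H](O[Si](C)(C)C(C)(C)C)CC[C@](C)(O)C[C@H](OCc2ccc(OC)cc2)[C@H]1CCO | intermediate
17 | 3β-(TBS-oxy)-10α-hydroxy-8α-(PMB-oxy)-13-norgermacr-4Z-en-12,6α-olide | C1C(=O)O[C@@H]2/C=C(/C)[C@@H](O[Si](C)(C)C(C)(C)C)CC[C@](C)(O)C[C@H](OCc3ccc(OC)cc3)[C@@H]12 | intermediate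
18 | 13-(dimethylamino) Mannich base of 17 (C11 epimers) | CN(C)CC1C(=O)O[C@@H]2/C=C(/C)[C@@H](O[Si](C)(C)C(C)(C)C)CC[C@](C)(O)C[C@H](OCc3ccc(OC)cc3)[C@@H]12 | intermediate (not isolated)
19 | 13-(trimethylammonio) iodide of 17 (C11 epimers) | C[N+](C)(C)CC1C(=O)O[C@@H]2/C=C(/C)[C@@H](O[Si](C)(C)C(C)(C)C)CC[C@](C)(O)C[C@H](OCc3ccc(OC)cc3)[C@@H]12.[I-] | intermediate (not isolated)
20 | 3β-(TBS-oxy)-10α-hydroxy-8α-(PMB-oxy)germacra-4Z,11(13)-dien-12,6α-olide | C=C1C(=O)O[C@@H]2/C=C(/C)[C@@H](O[Si](C)(C)C(C)(C)C)CC[C@](C)(O)C[C@H](OCc3ccc(OC)cc3)[C@@H]12 | intermediate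
21 | 3β-(TBS-oxy)-8α,10α-dihydroxygermacra-4Z,11(13)-dien-12,6α-olide | C=C1C(=O)O[C@@H]2/C=C(/C)[C@@H](O[Si](C)(C)C(C)(C)C)CC[C@](C)(O)C[C@H](O)[C@@H]12 | intermediate
22 | isobutyric acid | CC(C)C(=O)O | starting material
23 | 3β-(TBS-oxy)-10α-hydroxy-8β-(isobutyryloxy)germacra-4Z,11(13)-dien-12,6α-olide | C=C1C(=O)O[C@@H]2/C=C(/C)[C@@H](O[Si](C)(C)C(C)(C)C)CC[C@](C)(O)C[C@@H](OC(=O)C(C)C)[C@@H]12 | intermediate
24 | 3β,10α-dihydroxy-8β-(isobutyryloxy)germacra-4Z,11(13)-dien-12,6α-olide (CNP0163972.1) | C=C1C(=O)O[C@@H]2/C=C(/C)[C@@H](O)CC[C@](C)(O)C[C@@H](OC(=O)C(C)C)[C@@H]12 | target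

Total step count: 14. Longest linear sequence: 13 steps (steps 1–3 and 5–14, from 1).

Steps most likely to fail

Step 7. The potassium enolate 13 may expel p-methoxybenzyl oxide from C8 (E1cB) before it is alkylated, so that the C8 oxygen is lost. The fallback replaces the oxygen by silicon, which cannot leave as an anion; it sets out from 4 and returns at 15. Lithium (dimethylphenylsilyl)acetylide (from ethynyldimethylphenylsilane and n-BuLi) is added to 4 to give (1S,4S,6S)-4-(TBS-oxy)-1-[(dimethylphenylsilyl)ethynyl]-3-methyl-6-(prop-1-en-2-yl)cyclohex-2-en-1-ol F1. LiAlH4 should reduce it to the (E)-vinylsilane, (1S,4S,6S)-4-(TBS-oxy)-1-[(E)-2-(dimethylphenylsilyl)ethenyl]-3-methyl-6-(prop-1-en-2-yl)cyclohex-2-en-1-ol F2. KN(SiMe3)2/18-crown-6 followed by ethyl iodoacetate should give, by the same chair rearrangement and alkylation anti to silicon, ethyl 3β-(TBS-oxy)-8α-(dimethylphenylsilyl)-6-oxo-13-norgermacra-1(10)E,4Z-dien-12-oate F3. Fleming–Tamao oxidation with mercury diacetate Hg(OAc)2 and peracetic acid (AcOH, NaOAc) converts C–Si into C–OH with retention and is expected to epoxidize C1=C10 from the outer face in the same operation, giving ethyl 1β,10α-epoxy-8α-hydroxy-3β-(TBS-oxy)-6-oxo-13-norgermacr-4Z-en-12-oate F4. 4-Methoxybenzyl trichloroacetimidate with catalytic La(OTf)3 then returns 15.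

Step 9. Hydride delivery to the C6 carbonyl may show poor facial selectivity if the lithium chelate does not form in the medium ring. The fallback uses reagent control and a separate hydride step; it sets out from 15 and returns at 16. Corey–Bakshi–Shibata reduction with (R)-2-methyl-CBS-oxazaborolidine and BH3·SMe2 (the alkenyl side acting as the large group) should give ethyl 1β,10α-epoxy-6α-hydroxy-3β-(TBS-oxy)-8α-(PMB-oxy)-13-norgermacr-4Z-en-12-oate F5. LiEt3BH in THF then reduces the ester (or the lactone formed from it) and opens the epoxide at C1 to give 16.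

Step 13. Substitution at the hindered C8 may give way to elimination of the activated alcohol or to conjugate addition of the reagents to the methylene lactone. The fallback inverts C8 by oxidation and reduction; it sets out from 21 and returns at 23. Dess–Martin periodinane should give 3β-(TBS-oxy)-10α-hydroxy-8-oxogermacra-4Z,11(13)-dien-12,6α-olide F6. Luche reduction (NaBH4, CeCl3·7H2O, MeOH, −78 °C), with hydride expected from the α face anti to C11 on C7, should give 3β-(TBS-oxy)-8β,10α-dihydroxygermacra-4Z,11(13)-dien-12,6α-olide F7. Isobutyric anhydride with DMAP in pyridine at 0 °C then acylates the secondary 8β-hydroxyl to give 23.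

Further compounds
F1 | step 7 | (1S,4S,6S)-4-(TBS-oxy)-1-[(dimethylphenylsilyl)ethynyl]-3-methyl-6-(prop-1-en-2-yl)cyclohex-2-en-1-ol | CC(C)(C)[Si](C)(C)O[C@@H]1C(C)=C[C@@](O)(C#C[Si](C)(C)c2ccccc2)[C@H](C(C)=C)C1
F2 | step 7 | (1S,4S,6S)-4-(TBS-oxy)-1-[(E)-2-(dimethylphenylsilyl)ethenyl]-3-methyl-6-(prop-1-en-2-yl)cyclohex-2-en-1-ol | CC(C)(C)[Si](C)(C)O[C@@H]1C(C)=C[C@@](O)(/C=C/[Si](C)(C)c2ccccc2)[C@H](C(C)=C)C1
F3 | step 7 | ethyl 3β-(TBS-oxy)-8α-(dimethylphenylsilyl)-6-oxo-13-norgermacra-1(10)E,4Z-dien-12-oate | O=C1/C=C(/C)[C@@H](O[Si](C)(C)C(C)(C)C)C/C=C(C)/C[C@H]([Si](C)(C)c2ccccc2)[C@H]1CC(=O)OCC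
F4 | step 7 | ethyl 1β,10α-epoxy-8α-hydroxy-3β-(TBS-oxy)-6-oxo-13-norgermacr-4Z-en-12-oate | O=C1/C=C(/C)[C@@H](O[Si](C)(C)C(C)(C)C)C[C@H]2O[C@]2(C)C[C@H](O)[C@H]1CC(=O)OCC
F5 | step 9 | ethyl 1β,10α-epoxy-6α-hydroxy-3β-(TBS-oxy)-8α-(PMB-oxy)-13-norgermacr-4Z-en-12-oate | O[C@@H]1/C=C(/C)[C@@H](O[Si](C)(C)C(C)(C)C)C[C@H]2O[C@]2(C)C[C@H](OCc3ccc(OC)cc3)[C@H]1CC(=O)OCC
F6 | step 13 | 3β-(TBS-oxy)-10α-hydroxy-8-oxogermacra-4Z,11(13)-dien-12,6α-olide | C=C1C(=O)O[C@@H]2/C=C(/C)[C@@H](O[Si](C)(C)C(C)(C)C)CC[C@](C)(O)CC(=O)[C@@H]12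
F7 | step 13 | 3β-(TBS-oxy)-8β,10α-dihydroxygermacra-4Z,11(13)-dien-12,6α-olide | C=C1C(=O)O[C@@H]2/C=C(/C)[C@@H](O[Si](C)(C)C(C)(C)C)CC[C@](C)(O)C[C@@H](O)[C@@H]12
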